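Celacinnine's 13-membered ring is numbered N1 (lactam NH), C2 (C=O), C3, C4 (phenyl, S), N5, C6–C9, N10 (cinnamoylated), C11–C13. The feature used is the trimethylene bridge C11–C13 flanked by two acylated nitrogens, N1 and N10: it is the footprint of an amidomethyl cation on N1 joined to an N-vinyl amide on N10, so the ring is cut at C12–C13. One operation lets the acyliminium carbon C13 (from formaldehyde) take the enamide β-carbon C12, closing the macrocycle, then reduces C11 to CH2 with a silane. The precursor is the open chain with an N1 acetoxymethyl amide, an N5 2-nitrobenzenesulfonamide and the N10 N-vinyl cinnamamide, all installed under base.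

Key step: step 8

Remark on the precursor: the leaving group on the N1 aminal carbon is acetate, not a methyl ether, because etherification needs acid in methanol, which would add methanol across the N-vinyl amide, and N5 is masked as a nosyl amide that is put on the primary amine and then alkylated, because trifluoroacetylating a hindered secondary amine beside a primary amide and an enamide risks nitrile formation and C-acylation.

Step 1
Reactants: 1 (E)-cinnamamide; 2 vinyl bromide
Product: 3 (E)-N-vinylcinnamamide
Conditions: CuI (10 mol%), MeNHCH2CH2NHMe (20 mol%), K2CO3 (2 equiv), 2 (1 M in THF, 3 equiv), toluene, 90 °C, sealed tube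
Reagents that add atoms: none
Why: Goldberg-type copper-catalysed amidation of a vinyl halide is general for primary amides, and the secondary enamide formed is a poorer coupling partner than 1, so the reaction should stop after one vinyl group.

Step 2
Reactants: 3 (E)-N-vinylcinnamamide; 4 1,4-dibromobutane
Product: 5 (E)-N-(4-bromobutyl)-N-vinylcinnamamide
Conditions: NaH (1.1 equiv), DMF, 0 °C; then 4 (5 equiv), 0 °C → rt
Reagents that add atoms: none
Why: SN2 N-alkylation of the amidate of a secondary N-vinyl amide is the usual entry to N-alkyl-N-vinyl amides, and the large excess of dibromide should leave the second bromide unreacted.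

Step 3
Reactants: 6 (S)-3-amino-3-phenylpropanoic acid
Product: 7 (S)-3-[(2-nitrophenyl)sulfonylamino]-3-phenylpropanoic acid
Conditions: 2-NO2C6H4SO2Cl (1.2 equiv), 1 M aq. NaOH, dioxane, 0 °C → rt; then 1 M HCl to pH 2
Reagents that add atoms: 2-nitrobenzenesulfonyl chloride, O=S(=O)(Cl)c1ccccc1[N+](=O)[O-]
Why: Schotten–Baumann N-sulfonylation in aqueous base leaves the carboxylate alone, and the C4 stereocentre (S), which comes in with 6 and bears no acidic hydrogen, is not touched.

Step 4
Reactants: 7 (S)-3-[(2-nitrophenyl)sulfonylamino]-3-phenylpropanoic acid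
Product: 9 (S)-3-[(2-nitrophenyl)sulfonylamino]-3-phenylpropanamide, via isobutyl carbonic mixed anhydride 8 (not isolated)
Conditions: iBuOCOCl (1.1 equiv), N-methylmorpholine (1.1 equiv), THF, −15 °C; then 28% aq. NH3 (5 equiv), −15 °C → rt
Reagents that add atoms: ammonia, N; isobutyl chloroformate, CC(C)COC(=O)Cl (its atoms stay only in 8)
Why: Mixed carbonic anhydride amidation, in which ammonia should attack the acyl carbonyl of 8 in preference to the carbonate carbonyl and give the primary amide without affecting the sulfonamide or C4.

Step 5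
Reactants: 9 (S)-3-[(2-nitrophenyl)sulfonylamino]-3-phenylpropanamide; 5 (E)-N-(4-bromobutyl)-N-vinylcinnamamide
Product: 10 (S)-3-{(2-nitrophenylsulfonyl)[4-(N-vinylcinnamamido)butyl]amino}-3-phenylpropanamide
Conditions: 5 (1.2 equiv), K2CO3 (2 equiv), KI (10 mol%), DMF, 50 °C
Reagents that add atoms: none
Why: Fukuyama alkylation, in which carbonate deprotonates only the acidic nosyl amide N–H and its anion displaces the primary halide by SN2 (after Finkelstein exchange), while the primary amide, the enamide and the cinnamoyl group are inert to carbonate.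

Step 6
Reactants: 10 (S)-3-{(2-nitrophenylsulfonyl)[4-(N-vinylcinnamamido)butyl]amino}-3-phenylpropanamide; 11 formaldehyde
Product: 12 (S)-N-(hydroxymethyl)-3-{(2-nitrophenylsulfonyl)[4-(N-vinylcinnamamido)butyl]amino}-3-phenylpropanamide
Conditions: 37% aq. CH2O (5 equiv), K2CO3 (0.2 equiv), THF, 40 °C; pH 7 buffer work-up, crude product used directly
Reagents that add atoms: none
Why: Base-catalysed N-hydroxymethylation (methylolation) of a primary amide is a reversible addition that needs no acid, so the acid-labile N-vinyl amide should survive and excess aldehyde should drive monoaddition at the only N–H group.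

Step 7
Reactants: 12 (S)-N-(hydroxymethyl)-3-{(2-nitrophenylsulfonyl)[4-(N-vinylcinnamamido)butyl]amino}-3-phenylpropanamide
Product: 13 (S)-N-(acetoxymethyl)-3-{(2-nitrophenylsulfonyl)[4-(N-vinylcinnamamido)butyl]amino}-3-phenylpropanamide
Conditions: Ac2O (2 equiv), pyridine (4 equiv), DMAP (5 mol%), CH2Cl2, 0 °C
Reagents that add atoms: acetic anhydride, CC(=O)OC(C)=O
Why: DMAP-catalysed O-acetylation of the hemiaminal hydroxyl gives an N-(acyloxymethyl) amide, a classical amidoalkylating agent, under basic conditions in which neither the enamide nor the aminal carbon ionises.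

Step 8
Reactants: 13 (S)-N-(acetoxymethyl)-3-{(2-nitrophenylsulfonyl)[4-(N-vinylcinnamamido)butyl]amino}-3-phenylpropanamide
Product: 17 N5-(2-nitrophenylsulfonyl)celacinnine, via N1 methylene N-acyliminium ion 14 (not isolated), via ring-closed N10 acyliminium ion 15 (not isolated), via C2-oxygen-bridged oxazine 16 (not isolated)
Conditions: 13 added over 8 h to BF3·OEt2 (3 equiv), CH2Cl2 (1 mM final), 4 Å MS, −20 °C → 0 °C; then Et3SiH (10 equiv), 0 °C → rt; aq. NaHCO3
Reagents that add atoms: none
Why: Proposed new method: BF3·OEt2 removes acetate from the N1 aminal carbon to give the N–H acyliminium ion 14, whose methylene carbon C13 is attacked by the nucleophilic β-carbon C12 of the N10 enamide, so the C12–C13 bond and the 13-membered ring form together and the charge moves to C11 as the N10 acyliminium ion 15; this ion should be held reversibly by the neighbouring C2 oxygen as the six-membered cyclic imidate 16 until Et3SiH is added, when the Lewis acid reopens it and hydride turns C11 into a methylene. The closest known reaction types are Lewis-acid substitution of N-(acyloxyalkyl) N–H amides by π-nucleophiles (amidoalkylation through N-acyliminium ions), aza-ene-type additions of enamides and enecarbamates to N-acylimines, and N-acyliminium cyclisations of tertiary enamides to five- to seven-membered rings; a macrocyclic version is not known. The closure is 13-endo at the iminium carbon and endo with respect to the enamide alkene, both π bonds ending inside the ring, and high dilution with slow addition of 13 is what should favour it over chain growth. No stereocentre is created, since C11 is stereogenic only in 16 and ends as CH2, and C4 has no acidic or ionisable position under these conditions. The step needs the cation to go to the enamide carbon alone: N5 is a non-nucleophilic sulfonamide, the cinnamoyl alkene and both phenyl rings are far weaker π-nucleophiles than the enamide, the N10→C11=C12 polarisation directs attack to C12, and the silane is withheld until the ring is closed so that neither 14 nor a protonated enamide is reduced.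

Step 9
Reactants: 17 N5-(2-nitrophenylsulfonyl)celacinnine
Product: 18 celacinnine
Conditions: PhSH (3 equiv), K2CO3 (4 equiv), MeCN, rt
Reagents that add atoms: none
Why: Fukuyama deprotection, in which thiophenolate adds ipso to the 2-nitroarene (SNAr via a Meisenheimer adduct), sulfur dioxide is lost and the secondary amine N5 is freed, while the lactam, the tertiary cinnamamide (a poor and reversible thiol acceptor) and C4 should be unaffected.

Compound list
1 | (E)-cinnamamide, (2E)-3-phenylprop-2-enamide | NC(=O)/C=C/c1ccccc1 | starting material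
2 | vinyl bromide (bromoethene) | C=CBr | starting material
3 | (E)-N-vinylcinnamamide, (2E)-N-ethenyl-3-phenylprop-2-enamide | C=CNC(=O)/C=C/c1ccccc1 | intermediate
4 | 1,4-dibromobutane | BrCCCCBr | starting material
5 | (E)-N-(4-bromobutyl)-N-vinylcinnamamide | BrCCCCN(C=C)C(=O)/C=C/c1ccccc1 | intermediate
6 | (S)-3-amino-3-phenylpropanoic acid | N[C@@H](CC(=O)O)c1ccccc1 | starting material
7 | (S)-3-[(2-nitrophenyl)sulfonylamino]-3-phenylpropanoic acid | O=C(O)C[C@@H](c1ccccc1)NS(=O)(=O)c1ccccc1[N+](=O)[O-] | intermediate
8 | mixed anhydride of 7 with isobutyl hydrogen carbonate | CC(C)COC(=O)OC(=O)C[C@@H](c1ccccc1)NS(=O)(=O)c1ccccc1[N+](=O)[O-] | intermediate (not isolated)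
9 | (S)-3-[(2-nitrophenyl)sulfonylamino]-3-phenylpropanamide | NC(=O)C[C@@H](c1ccccc1)NS(=O)(=O)c1ccccc1[N+](=O)[O-] | intermediate
10 | (S)-3-{(2-nitrophenylsulfonyl)[4-(N-vinylcinnamamido)butyl]amino}-3-phenylpropanamide | NC(=O)C[C@@H](c1ccccc1)N(CCCCN(C=C)C(=O)/C=C/c1ccccc1)S(=O)(=O)c1ccccc1[N+](=O)[O-] | intermediate
11 | formaldehyde | C=O | starting material
12 | (S)-N-(hydroxymethyl)-3-{(2-nitrophenylsulfonyl)[4-(N-vinylcinnamamido)butyl]amino}-3-phenylpropanamide | OCNC(=O)C[C@@H](c1ccccc1)N(CCCCN(C=C)C(=O)/C=C/c1ccccc1)S(=O)(=O)c1ccccc1[N+](=O)[O-] | intermediate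
13 | (S)-N-(acetoxymethyl)-3-{(2-nitrophenylsulfonyl)[4-(N-vinylcinnamamido)butyl]amino}-3-phenylpropanamide (key-step precursor) | CC(=O)OCNC(=O)C[C@@H](c1ccccc1)N(CCCCN(C=C)C(=O)/C=C/c1ccccc1)S(=O)(=O)c1ccccc1[N+](=O)[O-] | intermediate
14 | N1 methylene N-acyliminium ion derived from 13 by loss of acetate | C=[NH+]C(=O)C[C@@H](c1ccccc1)N(CCCCN(C=C)C(=O)/C=C/c1ccccc1)S(=O)(=O)c1ccccc1[N+](=O)[O-] | intermediate (not isolated)
15 | ring-closed 13-membered N10 acyliminium ion (cation at C11, S at C4) | O=C1C[C@@H](c2ccccc2)N(S(=O)(=O)c2ccccc2[N+](=O)[O-])CCCC[N+](C(=O)/C=C/c2ccccc2)=CCCN1 | intermediate (not isolated)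
16 | bicyclic cyclic imidate: 5,6-dihydro-4H-1,3-oxazine made of the C2 oxygen, C2, N1, C13, C12 and C11 within the 13-membered ring (S at C4, C11 epimers) | C12=NCCC(O1)N(C(=O)/C=C/c1ccccc1)CCCCN(S(=O)(=O)c1ccccc1[N+](=O)[O-])[C@H](c1ccccc1)C2 | intermediate (not isolated)
17 | N5-(2-nitrophenylsulfonyl)celacinnine, (2S)-1-(2-nitrophenylsulfonyl)-2-phenyl-9-[(E)-3-phenylprop-2-enoyl]-1,5,9-triazacyclotridecan-4-one (key-step product) | O=C1C[C@@H](c2ccccc2)N(S(=O)(=O)c2ccccc2[N+](=O)[O-])CCCCN(C(=O)/C=C/c2ccccc2)CCCN1 | intermediate
18 | celacinnine, (2S)-2-phenyl-9-[(E)-3-phenylprop-2-enoyl]-1,5,9-triazacyclotridecan-4-one | O=C1C[C@@H](c2ccccc2)NCCCCN(C(=O)/C=C/c2ccccc2)CCCN1 | target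

Total step count: 9.
Longest linear sequence: 7 steps (6 → 7 → 9 → 10 → 12 → 13 → 17 → 18; the branch 1 → 3 → 5 joins at step 5 and is equally long).

Steps most likely to fail

1. Step 8 (Proposed new method). The acyliminium ion may be captured by the enamide of a second molecule and give chain growth instead of the 13-membered ring. Protic acid formed in the flask may also protonate the enamide before it can act as the nucleophile. The fallback uses known chemistry and closes the same ring at N5–C6 by an intramolecular Fukuyama–Mitsunobu alkylation; it sets out from 7 and comes back at 17. Excess 4-aminobutan-1-ol is monoalkylated with tert-butyl (3-bromopropyl)carbamate (K2CO3, MeCN) to give tert-butyl {3-[(4-hydroxybutyl)amino]propyl}carbamate F1. Selective N-acylation with (E)-cinnamoyl chloride (CH2Cl2, aq. NaHCO3, 0 °C) gives tert-butyl {3-[N-(4-hydroxybutyl)cinnamamido]propyl}carbamate F2. HCl in dioxane, then aqueous K2CO3, frees (E)-N-(3-aminopropyl)-N-(4-hydroxybutyl)cinnamamide F3. Amide coupling of F3 with acid 7 (EDC·HCl, HOBt, iPr2NEt, DMF) gives the open-chain (S)-N-{3-[N-(4-hydroxybutyl)cinnamamido]propyl}-3-[(2-nitrophenyl)sulfonylamino]-3-phenylpropanamide F4. PPh3 and DIAD in THF–toluene under high dilution should then join the nosyl amide nitrogen to the hydroxyl-bearing carbon and give 17, which goes on through step 9.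

2. Step 6. The hemiaminal may revert to amide and formaldehyde during isolation, or a second formaldehyde may add, so that impure material reaches the acetylation. The fallback sets out from 10 and comes back at 13. An Einhorn-type three-component condensation of 10 with aqueous formaldehyde and morpholine (EtOH, rt → 50 °C, no acid) should give the stable N-Mannich base (S)-N-(morpholinomethyl)-3-{(2-nitrophenylsulfonyl)[4-(N-vinylcinnamamido)butyl]amino}-3-phenylpropanamide F5, which can be purified. Ac2O with NaOAc in CH2Cl2 (0 °C → rt) then acylates the morpholine nitrogen and passes the aminal carbon to acetate, giving 13.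

3. Step 1. Volatile vinyl bromide may be lost, the diene-like product may polymerise at 90 °C, or turnover may stall on the unsaturated primary amide. The fallback acylates a nitrogen that already carries the vinyl group; it does not pass through 1 or 2, sets out from commercial N-vinylformamide and comes back at 3. The sodium salt of N-vinylformamide (NaH, THF, 0 °C) is acylated with (E)-cinnamoyl chloride to the mixed imide (E)-N-formyl-N-vinylcinnamamide F6, and K2CO3 in MeOH at 0 °C removes the more electrophilic formyl group to leave 3.

Further compounds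
F1 | step 8 | tert-butyl {3-[(4-hydroxybutyl)amino]propyl}carbamate | CC(C)(C)OC(=O)NCCCNCCCCO
F2 | step 8 | tert-butyl {3-[N-(4-hydroxybutyl)cinnamamido]propyl}carbamate | CC(C)(C)OC(=O)NCCCN(CCCCO)C(=O)/C=C/c1ccccc1
F3 | step 8 | (E)-N-(3-aminopropyl)-N-(4-hydroxybutyl)cinnamamide | NCCCN(CCCCO)C(=O)/C=C/c1ccccc1
F4 | step 8 | (S)-N-{3-[N-(4-hydroxybutyl)cinnamamido]propyl}-3-[(2-nitrophenyl)sulfonylamino]-3-phenylpropanamide | O=C(NCCCN(CCCCO)C(=O)/C=C/c1ccccc1)C[C@@H](c1ccccc1)NS(=O)(=O)c1ccccc1[N+](=O)[O-]
F5 | step 6 | (S)-N-(morpholinomethyl)-3-{(2-nitrophenylsulfonyl)[4-(N-vinylcinnamamido)butyl]amino}-3-phenylpropanamide | O=C(NCN1CCOCC1)C[C@@H](c1ccccc1)N(CCCCN(C=C)C(=O)/C=C/c1ccccc1)S(=O)(=O)c1ccccc1[N+](=O)[O-]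
F6 | step 1 | (E)-N-formyl-N-vinylcinnamamide | O=CN(C=C)C(=O)/C=C/c1ccccc1
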